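**Assumptions**
- The target SMILES is read as the C2-symmetric (R,R) isomer (descriptors for the enol tautomer as drawn); the meso isomer is a by-product to be removed.
- Which antipode of the step-2 catalyst gives the R centres cannot be predicted with certainty; it is fixed by one calibration run (both antipodes are commercial) and the route is written for that antipode.

**Retrosynthetic overview**
1. The aromatic ring is bought: phloroglucinol (1) + hexanoyl chloride (2) ⇒ hexanoylphloroglucinol (3).
2. Both Ar–CH(iPr) bonds and both stereocentres: 3 + 2 × (E)-4-methylpent-2-enal (4) ⇒ bis-dihydrocoumarin 5 by a double enantioselective NHC annulation (two lactone rings at once). The lactones are activated esters that already hold C1 and C2 of each future trione ring.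
3. Each cyclohexanetrione ring is cut at C1–C6 and C2–C3: the C(=O)–CH2 unit of a lactone of 5 + the four-carbon unit of keto ester 7 (from dimethylketene dimer 6) ⇒ target 8 by a one-pot double Claisen/Dieckmann.
4. Ring order: benzene (purchased) → two δ-lactones together (step 2) → both trione carbocycles together as the lactones open (step 4).

**Step 1**
Reactants: 1 phloroglucinol (benzene-1,3,5-triol); 2 hexanoyl chloride
Product: 3 1-(2,4,6-trihydroxyphenyl)hexan-1-one (hexanoylphloroglucinol)
Conditions: AlCl3 (4 equiv), CH2Cl2/MeNO2, 0 °C → rt; ice/1 M HCl
Reagents that add atoms: hexanoyl chloride (2), CCCCCC(=O)Cl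
Why: Friedel–Crafts C-acylation of the electron-rich triol stops at monoacylation because the Al-chelated aryl ketone is deactivated; no stereocentre.

**Step 2 (key step: two rings and both stereocentres in one operation)**
Reactants: 3 hexanoylphloroglucinol; 4 (E)-4-methylpent-2-enal (3 equiv)
Product: 5 (4R,10R)-6-hexanoyl-5-hydroxy-4,10-di(propan-2-yl)-3,4,9,10-tetrahydro-2H,8H-pyrano[2,3-f]chromene-2,8-dione. This is hexanoylphloroglucinol whose C3 and C5 each carry CH(iPr)CH2C(=O)– closed as aryl esters onto the 4-O and 6-O; the 2-OH is free and both CH(iPr) centres are R.
Conditions: chiral aminoindanol-derived N-mesityl triazolium chloride (15 mol%), DBU (30 mol%), 3,3′,5,5′-tetra-tert-butyldiphenoquinone (2.4 equiv), 4 Å MS, toluene, rt, 24–48 h; SiO2 chromatography to remove the (R,S)/(S,R) diastereomer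
Reagents that add atoms: (E)-4-methylpent-2-enal (4), CC(C)/C=C/C=O (two equivalents incorporated)
Why: Proposed new method: the carbene adds to the enal and the Breslow intermediate is oxidised by the diphenoquinone to a chiral α,β-unsaturated acyl azolium; the acylphloroglucinol phenoxide then attacks its β-carbon through C3 and then C5 (Michael addition, or O-acylation followed by Coates–Claisen [3,3] shift) on the face left open by the aminoindanol backbone, and each acyl azolium is trapped by the neighbouring OH to close a δ-lactone and release the catalyst, so both CH(iPr) centres are set under catalyst control with statistical (Horeau) enrichment of the (R,R) isomer; the closest known reaction type is the enantioselective oxidative NHC [3+3] annulation of enals with 1,3-dicarbonyls and naphthols, and any regioisomeric (linear) bis-lactone has the same C–C bonds and stereocentres and converges in step 4.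

**Step 3**
Reactants: 6 2,2,4,4-tetramethylcyclobutane-1,3-dione (dimethylketene dimer)
Product: 7 methyl 2,2,4-trimethyl-3-oxopentanoate
Conditions: NaOMe (5 mol%), MeOH, reflux; AcOH quench, distil
Reagents that add atoms: methanol, CO
Why: Base-catalysed retro-Claisen ring-opening (alcoholysis) of the strained, non-enolisable β-diketone is a known, high-yielding reaction; no stereocentre.

**Step 4 (both carbocycles in one pot)**
Reactants: 5 bis-dihydrocoumarin; 7 methyl 2,2,4-trimethyl-3-oxopentanoate (6 equiv)
Product: 8 Myrtucommulone F, 1-{2,4,6-trihydroxy-3,5-bis[(1R)-1-(2-hydroxy-3,3,5,5-tetramethyl-4,6-dioxocyclohex-1-en-1-yl)-2-methylpropyl]phenyl}hexan-1-one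
Conditions: 7, LDA (5.8 equiv), THF, −78 °C; add 5, −78 → 0 °C; then t-BuOK (3 equiv), 0 °C → rt; cold pH 3 citrate quench
Reagents that add atoms: methyl 2,2,4-trimethyl-3-oxopentanoate (7), COC(=O)C(C)(C)C(=O)C(C)C (two equivalents; OMe is lost as methanol)
Why: Proposed new method: the tetrasubstituted lithium enolate of 7 is C-acylated by each aryl lactone (crossed Claisen made favourable by loss of the stabilised acylphloroglucinol phenoxide), and the only enolisable position of each resulting methyl 2,2,4,4-tetramethyl-3,5-dioxoalkanoate (the former lactone CH2) then closes onto the ester in a 6-membered Dieckmann driven by deprotonation of the acidic trione; the closest known reactions are the C-acylation of this same enolate by acyl chlorides and the base-mediated Dieckmann closure of methyl 2,2,4,4-tetramethyl-3,5-dioxohexanoate to syncarpic acid, and the stereocentres are β to the reacting carbonyls, have no bond made or broken, and are held in polyanions that disfavour retro-Michael loss of syncarpate.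

**Compound list**
1 | phloroglucinol (benzene-1,3,5-triol) | Oc1cc(O)cc(O)c1 | starting material
2 | hexanoyl chloride | CCCCCC(=O)Cl | starting material
3 | 1-(2,4,6-trihydroxyphenyl)hexan-1-one | CCCCCC(=O)c1c(O)cc(O)cc1O | intermediate
4 | (E)-4-methylpent-2-enal | CC(C)/C=C/C=O | starting material
5 | (4R,10R)-6-hexanoyl-5-hydroxy-4,10-di(propan-2-yl)-3,4,9,10-tetrahydro-2H,8H-pyrano[2,3-f]chromene-2,8-dione | CCCCCC(=O)c1c(O)c2[C@@H](C(C)C)CC(=O)Oc2c2[C@@H](C(C)C)CC(=O)Oc12 | intermediate
6 | 2,2,4,4-tetramethylcyclobutane-1,3-dione | CC1(C)C(=O)C(C)(C)C1=O | starting material
7 | methyl 2,2,4-trimethyl-3-oxopentanoate | COC(=O)C(C)(C)C(=O)C(C)C | intermediate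
8 | Myrtucommulone F | CCCCCC(=O)c1c(O)c([C@H](C2=C(O)C(C)(C)C(=O)C(C)(C)C2=O)C(C)C)c(O)c([C@H](C2=C(O)C(C)(C)C(=O)C(C)(C)C2=O)C(C)C)c1O | target

**Totals**
Total steps: 4. Longest linear sequence: 3 (steps 1 → 2 → 4).

**Three steps most likely to fail, with fallbacks**
- **Step 2.** Risks: the second annulation on the less nucleophilic mono-lactone, γ-deprotonation of the acyl azolium, oxidant incompatibility with the phenol, or insufficient ee. Fallback: switch to iminium catalysis, using a diarylprolinol silyl ether to effect a double Friedel–Crafts/hemiacetalisation of 3 with 4 to the bis-lactol, then oxidise the lactols (Ag2CO3/Celite or TEMPO/PhI(OAc)2) to 5. This costs one extra step.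
- **Step 4.** Risks: the hindered enolate may deprotonate rather than acylate, the hexanoyl enolate may attack the adjacent lactone (Baker–Venkataraman-type), or the non-enolisable 1,3-diketone may undergo retro-Claisen cleavage. Fallback: saponify 5 and per-benzylate the phenols, convert the bis-acid to the bis-acid chloride, C-acylate the enolate of 7 (directly precedented with acid chlorides), carry out the double Dieckmann with NaOMe, and remove the benzyl groups by hydrogenolysis.
- **Step 1.** Risks: O-acylation or diacylation and a modest yield. Fallback: Houben–Hoesch reaction of phloroglucinol with hexanenitrile (ZnCl2, HCl gas, Et2O), then hydrolysis of the ketimine, which stops cleanly at the mono-ketone.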